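**Plan**
1. Retrosynthesis first cuts the four ester C–O bonds (the C7 ester is made last), then C4–C11 (Stille coupling of a C4 enol triflate) and the C5=C6 unsaturation (dehydrogenation of a C7 ketone).
2. The cyclopentene ring (C5–C6–C7–C8–C9) has oxygen on C7 next to the tertiary carbinol C8 with its C10 arm. This is an α-ketol pattern, so C8–C9 is cut by a retro-1,2-shift to a cyclobutanol (ring C5–C6–C7–C9) whose C7 carries OH and the chain C8(=O)–C10H2–O-isovaleryl.
3. The cyclobutane is cut at C5–C6 and C7–C9 ([2+2]) into 1,1-dimethoxyethene and an Achmatowicz enone (C1, O2, C3, C4, C5, C9) from furfuryl alcohol; C8 and C10 come from 1-ethoxyvinyllithium.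
4. Forward order: pyranone, then cis-fused cyclobutane, then acylcyclobutanol, then ring enlargement to the cyclopenta[c]pyran, then dienone, then the C1, C11 and C7 esters.
5. Stereochemistry: C1 by lipase resolution (a relay, reset at the end by equatorial acylation of the lactol); C9 and C5 by cycloaddition anti to the C1 substituent; C8 by the chelate-controlled shift with retention at C9; C7 by hydride delivery anti to the C10 arm; the side chain from (S)-3-methylpentanoic acid.

Key step: step 10

Remarks: Locants are iridoid numbers (C1 acetal carbon, O2, C3, C4, C5 and C9 ring fusion, C6, C7, C8, C10 on C8, C11 on C4); PMB = 4-methoxybenzyl, Tf = trifluoromethanesulfonyl. Assumptions: the lipase is taken to acylate the lactol enantiomer that gives (S)-3, and (S)-3-methylpentanoic acid 19 is taken as a purchasable acid.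

Step 1
Reactants: 1 furfuryl alcohol
Product: 2 6-hydroxy-2H-pyran-3(6H)-one (racemic lactol)
Conditions: mCPBA, CH2Cl2, 0 °C
Reagents that add atoms: mCPBA, O=C(OO)c1cccc(Cl)c1
Why: Achmatowicz oxidative ring expansion of the furfuryl alcohol (furan oxidation, opening to the ene-dione, hemiacetal closure) should give the pyranone, with C1 formed as a racemic, configurationally labile lactol.

Step 2
Reactants: 2 6-hydroxy-2H-pyran-3(6H)-one
Product: 3 (S)-6-acetoxy-2H-pyran-3(6H)-one
Conditions: lipase PS (immobilised), vinyl acetate, i-Pr2O, 25 °C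
Reagents that add atoms: vinyl acetate, C=COC(C)=O
Why: Lipase-catalysed dynamic kinetic resolution by irreversible transesterification: the lactol enantiomers interconvert by ring-chain tautomerism while the enzyme acylates one of them, which sets C1.

Step 3
Reactants: 3 (S)-6-acetoxy-2H-pyran-3(6H)-one
Product: 4 (R)-6-[(4-methoxybenzyl)oxy]-2H-pyran-3(6H)-one
Conditions: 4-methoxybenzyl alcohol, Pd2(dba)3·CHCl3 (2.5 mol %), PPh3 (10 mol %), CH2Cl2, 0 °C
Reagents that add atoms: 4-methoxybenzyl alcohol, COc1ccc(CO)cc1
Why: Tsuji–Trost-type allylic substitution at the anomeric carbon (palladium-catalysed O-glycosylation): ionisation and attack of the alcohol both occur anti to zerovalent palladium, so C1 is retained in space (the descriptor changes only through CIP priorities).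

Step 4
Reactants: 4 (R)-6-[(4-methoxybenzyl)oxy]-2H-pyran-3(6H)-one
Product: 5 photoadduct, 7,7-dimethoxycyclobutane (C5–C6–C7–C9) cis-fused to the 1-(PMB-oxy)tetrahydropyran-4-one
Conditions: 1,1-dimethoxyethene (10 equiv), hν (350 nm), CH2Cl2, −40 °C; then basic Al2O3
Reagents that add atoms: 1,1-dimethoxyethene, C=C(OC)OC
Why: Enone–alkene [2+2] photocycloaddition in the head-to-tail mode of an electron-rich alkene: the ketal carbon should bond to the β-carbon C9 and the CH2 to C5, the alkene should add anti to the pseudo-axial C1 PMB-oxy group (setting C9 and C5), and the alumina treatment secures the cis ring fusion by epimerisation at C5.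

Step 5
Reactants: 5 photoadduct ketone
Product: 6 C3=C4 enol triflate of 5
Conditions: KN(SiMe3)2, THF, −78 °C; then PhNTf2, −78 → 0 °C
Reagents that add atoms: N-phenylbis(trifluoromethanesulfonimide), O=S(=O)(N(c1ccccc1)S(=O)(=O)C(F)(F)F)C(F)(F)F
Why: Kinetic enolisation and O-triflation: the bulky base should take a proton from the unhindered C3 methylene and not from the C5 ring-fusion methine (whose enolate would place an exocyclic double bond on the cyclobutane), and the triflate stores the later C4–C11 bond while deactivating the O2–C3=C4 enol ether towards acid.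

Step 6
Reactants: 6 enol triflate ketal
Product: 7 cyclobutanone (C7 ketone)
Conditions: PPTS (cat.), acetone/H2O, 25 °C
Reagents that add atoms: water, O
Why: Acid-catalysed ketal hydrolysis: the dimethyl ketal ionises to a tertiary oxocarbenium ion far faster than the C1 acetal, whose ring oxygen is now conjugated with the enol triflate.

Step 7
Reactants: 7 cyclobutanone
Product: 8 tertiary cyclobutanol, C7 carrying OH (endo, cis to C1) and 1-ethoxyvinyl (exo, cis to H9)
Conditions: ethyl vinyl ether, t-BuLi, THF, −78 → 0 °C; then 7, −78 °C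
Reagents that add atoms: ethyl vinyl ether (as its α-lithio derivative), C=COCC
Why: 1,2-Addition of an α-alkoxyvinyllithium (acyl anion equivalent) to the strained ketone: attack on the convex face of the cis-fused bicycle should place the two-carbon unit exo and the C7 hydroxyl endo.

Step 8
Reactants: 8 ethoxyvinyl cyclobutanol
Product: 10 hydroxyacetyl cyclobutanol (C7–OH endo; C8 ketone; C10–OH), via ethyl hemiketal 9 (not isolated)
Conditions: OsO4 (2 mol %), NMO, acetone/H2O, 0 °C
Reagents that add atoms: N-methylmorpholine N-oxide, C[N+]1([O-])CCOCC1; water, O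
Why: Upjohn dihydroxylation of the most electron-rich alkene (the enol ether, not the triflate-deactivated C3=C4 bond) should give a hemiketal that loses ethanol to unveil the C8 ketone and the C10 hydroxyl.

Step 9
Reactants: 10 hydroxyacetyl cyclobutanol
Product: 11 C10 3-methylbutanoate of 10
Conditions: 3-methylbutanoyl chloride, pyridine, CH2Cl2, −20 °C
Reagents that add atoms: 3-methylbutanoyl chloride, CC(C)CC(=O)Cl
Why: Selective O-acylation of the primary C10 hydroxyl in the presence of the tertiary cyclobutanol installs the isovalerate before the rearrangement.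

Step 10
Reactants: 11 1-acylcyclobutanol
Product: 12 ring-expanded cyclopentanone (C7 ketone; C8 carrying OH cis to C1 and the isovaleryloxymethyl arm cis to H9; H5 and H9 cis)
Conditions: Al(Ot-Bu)3 (20 mol %), toluene, 60 °C
Reagents that add atoms: none
Why: The aluminium alkoxide of the C7 carbinol chelates the C8 carbonyl oxygen (O7–C7–C8–O8 syn-periplanar), and the C7–C9 bond, held perpendicular to the carbonyl plane, shifts with its electron pair to C8 while C7 becomes the ketone: an α-ketol (acyloin) rearrangement driven by release of cyclobutane strain. The closest known reaction type is the Lewis-acid or metal-alkoxide mediated ring enlargement of 1-acylcyclobutanols to 2-hydroxycyclopentanones, together with the chelate-controlled D-homoannulation of 17-hydroxy-20-keto steroids. The five-membered ring C5–C6–C7–C8–C9 is closed by this suprafacial 1,2-shift, a ring enlargement from four to five members in which C8 is inserted between C7 and C9, and not by a cyclisation. C9 migrates with retention, and the new C8 centre is fixed by the chelate: because the acyl group stands exo on C7 (step 7), C9 reaches the carbonyl face that leaves the C8 oxygen cis to C1 and the C10 arm cis to H9, as in the target. The step needs bond selectivity for C9 over C6: C9 is the more substituted, better migrating carbon, and the rotamer needed for C6 migration would push the C10 ester arm against C1 and its PMB-oxy group. It also needs the chelated (syn) over the open (anti) geometry, which the oxophilic aluminium centre in a non-coordinating solvent should secure.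

Step 11
Reactants: 12 cyclopentanone
Product: 13 dienone (C7 ketone, C5=C6, C3=C4)
Conditions: IBX, 4-methoxypyridine N-oxide, DMSO, 25 °C
Reagents that add atoms: none
Why: IBX dehydrogenation of a ketone through its enol: C6 is the only enolisable position of the C7 ketone, and the new C5=C6 bond is conjugated with O2–C3=C4, so a push-pull dienone should form without touching C8 or C9.

Step 12
Reactants: 13 dienone PMB acetal
Product: 14 C1 lactol of 13 (anomeric mixture)
Conditions: DDQ, CH2Cl2/pH 7 buffer, 0 °C
Reagents that add atoms: none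
Why: Oxidative cleavage of the 4-methoxybenzyl acetal by DDQ (benzylic hydride abstraction, then hydrolysis) should free the C1 lactol under neutral conditions; the lactol is expected to persist because its ring-opened form is a vinylogous acid that recloses.

Step 13
Reactants: 14 lactol
Product: 15 C1 3-methylbut-2-enoate of 14 (acyloxy cis to H9)
Conditions: 3-methylbut-2-enoic acid, DIC, DMAP (cat.), CH2Cl2, −20 °C
Reagents that add atoms: 3-methylbut-2-enoic acid, CC(C)=CC(=O)O
Why: Steglich esterification of the hemiacetal: the anomers equilibrate through the open form and the less hindered, more nucleophilic equatorial hydroxyl (anti to the C8 substituents) should be acylated, setting C1 as in the target (H1 and H9 trans-diaxial).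

Step 14
Reactants: 15 dienyl triflate
Product: 16 C11 alcohol (4-hydroxymethyl analogue of 15)
Conditions: Bu3SnCH2OH, Pd(PPh3)4 (5 mol %), LiCl, 1,4-dioxane, 80 °C
Reagents that add atoms: (tributylstannyl)methanol, CCCC[Sn](CO)(CCCC)CCCC
Why: Stille cross-coupling (Kosugi hydroxymethylation) of the electron-poor dienyl triflate should form the C4–C11 bond without touching the esters.

Step 15
Reactants: 16 C11 alcohol
Product: 17 C11 acetate of 16
Conditions: Ac2O, pyridine, DMAP (cat.), CH2Cl2, 0 °C
Reagents that add atoms: acetic anhydride, CC(=O)OC(C)=O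
Why: Acetylation of the primary allylic alcohol; the tertiary C8 hydroxyl should not react under these conditions.

Step 16
Reactants: 17 dienone
Product: 18 C7 alcohol of 17 (C7–OH trans to C8–OH, cis to H9)
Conditions: NaBH4, CeCl3·7H2O, MeOH/THF, −40 °C
Reagents that add atoms: none
Why: Luche 1,2-reduction: hydride should add to the C7 carbonyl from the face of the C8 hydroxyl, anti to the C10 acyloxymethyl arm, giving the C7 alcohol with the target configuration while the four esters survive at low temperature.

Step 17
Reactants: 18 C7 alcohol; 19 (S)-3-methylpentanoic acid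
Product: 20 target, (1S,6S,7R,7aS)-4-(acetoxymethyl)-7-hydroxy-7-[(3-methylbutanoyloxy)methyl]-6-[(3S)-3-methylpentanoyloxy]-1,6,7,7a-tetrahydrocyclopenta[c]pyran-1-yl 3-methylbut-2-enoate
Conditions: DCC, DMAP (cat.), CH2Cl2, 0 °C → rt
Reagents that add atoms: none
Why: Steglich esterification of the secondary allylic C7 alcohol proceeds with retention at C7 and without risk to the β-stereocentre of the acid, and the tertiary C8 hydroxyl should remain free.

**Compound list**
1 | furfuryl alcohol (furan-2-ylmethanol) | OCc1ccco1 | starting material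
2 | 6-hydroxy-2H-pyran-3(6H)-one (racemic lactol) | O=C1COC(O)C=C1 | intermediate
3 | (S)-6-acetoxy-2H-pyran-3(6H)-one | O=C1CO[C@@H](OC(C)=O)C=C1 | intermediate
4 | (R)-6-[(4-methoxybenzyl)oxy]-2H-pyran-3(6H)-one | O=C1CO[C@@H](OCc2ccc(OC)cc2)C=C1 | intermediate
5 | photoadduct: 7,7-dimethoxycyclobutane (C5–C6–C7–C9) cis-fused to the 1-(PMB-oxy)tetrahydropyran-4-one; cyclobutane anti to the PMB-oxy group | O=C1CO[C@@H](OCc2ccc(OC)cc2)[C@H]3[C@@H]1CC3(OC)OC | intermediate
6 | C3=C4 enol triflate of 5 | FC(F)(F)S(=O)(=O)OC1=CO[C@@H](OCc2ccc(OC)cc2)[C@H]3[C@@H]1CC3(OC)OC | intermediate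
7 | cyclobutanone (C7 ketone) of 6 | FC(F)(F)S(=O)(=O)OC1=CO[C@@H](OCc2ccc(OC)cc2)[C@H]3[C@@H]1CC3=O | intermediate
8 | tertiary cyclobutanol: C7 carries OH (endo, cis to C1) and 1-ethoxyvinyl (exo, cis to H9) | FC(F)(F)S(=O)(=O)OC1=CO[C@@H](OCc2ccc(OC)cc2)[C@H]3[C@@H]1C[C@]3(O)C(=C)OCC | intermediate
9 | ethyl hemiketal: C7 carries OH and a 1-ethoxy-1,2-dihydroxyethyl group (hemiketal carbon unassigned) | FC(F)(F)S(=O)(=O)OC1=CO[C@@H](OCc2ccc(OC)cc2)[C@H]3[C@@H]1C[C@]3(O)C(O)(CO)OCC | intermediate (not isolated)
10 | hydroxyacetyl cyclobutanol: C7 carries OH (endo) and C8(=O)–C10H2OH (exo) | FC(F)(F)S(=O)(=O)OC1=CO[C@@H](OCc2ccc(OC)cc2)[C@H]3[C@@H]1C[C@]3(O)C(=O)CO | intermediate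
11 | C10 3-methylbutanoate of 10 | FC(F)(F)S(=O)(=O)OC1=CO[C@@H](OCc2ccc(OC)cc2)[C@H]3[C@@H]1C[C@]3(O)C(=O)COC(=O)CC(C)C | intermediate
12 | ring-expanded cyclopentanone: C7 ketone, C8 with OH (cis to C1) and CH2O-isovaleryl (cis to H9), C4 triflate, C1 PMB acetal, H5 and H9 cis | O=C1C[C@@H]2C(OS(=O)(=O)C(F)(F)F)=CO[C@@H](OCc3ccc(OC)cc3)[C@@H]2[C@@]1(O)COC(=O)CC(C)C | intermediate
13 | dienone: 12 with the C5=C6 double bond | O=C1C=C2C(OS(=O)(=O)C(F)(F)F)=CO[C@@H](OCc3ccc(OC)cc3)[C@@H]2[C@@]1(O)COC(=O)CC(C)C | intermediate
14 | C1 lactol of 13 (anomeric mixture) | O=C1C=C2C(OS(=O)(=O)C(F)(F)F)=COC(O)[C@@H]2[C@@]1(O)COC(=O)CC(C)C | intermediate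
15 | C1 3-methylbut-2-enoate of 14 (acyloxy cis to H9) | O=C1C=C2C(OS(=O)(=O)C(F)(F)F)=CO[C@@H](OC(=O)C=C(C)C)[C@@H]2[C@@]1(O)COC(=O)CC(C)C | intermediate
16 | C11 alcohol: 4-(hydroxymethyl) analogue of 15 | O=C1C=C2C(CO)=CO[C@@H](OC(=O)C=C(C)C)[C@@H]2[C@@]1(O)COC(=O)CC(C)C | intermediate
17 | C11 acetate of 16 | O=C1C=C2C(COC(C)=O)=CO[C@@H](OC(=O)C=C(C)C)[C@@H]2[C@@]1(O)COC(=O)CC(C)C | intermediate
18 | C7 alcohol of 17 (C7–OH trans to C8–OH) | O[C@H]1C=C2C(COC(C)=O)=CO[C@@H](OC(=O)C=C(C)C)[C@@H]2[C@@]1(O)COC(=O)CC(C)C | intermediate
19 | (S)-3-methylpentanoic acid | CC[C@H](C)CC(=O)O | starting material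
20 | target (CNP0297662.1) | CC[C@H](C)CC(=O)O[C@H]1C=C2C(COC(C)=O)=CO[C@@H](OC(=O)C=C(C)C)[C@@H]2[C@@]1(O)COC(=O)CC(C)C | target

**Totals and risks**
Total step count: 17. Longest linear sequence: 17 steps (1 → 20).

Steps most likely to fail:

Step 10. The C6 methylene may migrate instead of the C9 ring-fusion carbon, or the shift may run through the open (anti) geometry and erode the C8 configuration. The fallback sets out from 7 and returns at 12. Ethynylmagnesium bromide adds from the convex face to give the 1-ethynylcyclobutanol F1. Cationic gold catalysis (Ph3PAuCl, AgSbF6, CH2Cl2) triggers a semipinacol-type ring expansion, in which the more substituted carbon is known to migrate, giving the α-methylene cyclopentanone F2. A CBS reduction, with the catalyst antipode chosen to deliver hydride to the convex face, gives the allylic alcohol F3 with the C7 hydroxyl cis to C1. VO(acac)2 with t-BuOOH delivers the epoxide oxygen to C8 syn to that hydroxyl, giving the spiro-epoxy alcohol F4. Dess–Martin oxidation gives the spiro-epoxy ketone F5, and opening at the primary C10 with caesium 3-methylbutanoate in DMF gives 12.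

Step 13. Anomeric selectivity in the acylation may be poor, or the lactol may be lost through its ring-opened form under base. The fallback sets out from 14 and returns at 15. Trichloroacetonitrile with catalytic DBU gives the thermodynamic axial C1 trichloroacetimidate F6. Displacement with 3-methylbut-2-enoic acid in CH2Cl2, without promoter, proceeds with inversion and gives the equatorial ester 15.

Step 14. Transmetalation of the hydroxymethyl stannane may be slow, with protodetriflation or thermal loss of the anomeric ester competing. The fallback sets out from 15 and returns at 18. Reductive carbonylation (Pd(OAc)2, 1,3-bis(diphenylphosphino)propane, CO, Et3SiH, DMF, 70 °C) gives the C11 aldehyde F7. Luche reduction of both the aldehyde and the C7 ketone gives the C7,C11 diol F8. Selective acetylation of the primary allylic hydroxyl (acetyl chloride, 2,4,6-collidine, −78 °C) gives 18.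

**Further compounds**
F1 | step 10 | 1-ethynylcyclobutanol: C7 carries OH (endo) and ethynyl (exo) | FC(F)(F)S(=O)(=O)OC1=CO[C@@H](OCc2ccc(OC)cc2)[C@H]3[C@@H]1C[C@]3(O)C#C
F2 | step 10 | α-methylene cyclopentanone (C7 ketone, exocyclic C8=C10H2) | O=C1C[C@@H]2C(OS(=O)(=O)C(F)(F)F)=CO[C@@H](OCc3ccc(OC)cc3)[C@@H]2C1=C
F3 | step 10 | allylic alcohol, C7–OH cis to C1 | O[C@@H]1C[C@@H]2C(OS(=O)(=O)C(F)(F)F)=CO[C@@H](OCc3ccc(OC)cc3)[C@@H]2C1=C
F4 | step 10 | spiro-epoxy alcohol, epoxide oxygen on C8 cis to the C7 hydroxyl and to C1 | O[C@@H]1C[C@@H]2C(OS(=O)(=O)C(F)(F)F)=CO[C@@H](OCc3ccc(OC)cc3)[C@@H]2[C@@]14CO4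
F5 | step 10 | spiro-epoxy ketone (C7 ketone, C8–C10 epoxide) | O=C1C[C@@H]2C(OS(=O)(=O)C(F)(F)F)=CO[C@@H](OCc3ccc(OC)cc3)[C@@H]2[C@@]14CO4
F6 | step 13 | C1 trichloroacetimidate of 14 (imidate trans to H9) | O=C1C=C2C(OS(=O)(=O)C(F)(F)F)=CO[C@H](OC(=N)C(Cl)(Cl)Cl)[C@@H]2[C@@]1(O)COC(=O)CC(C)C
F7 | step 14 | C11 aldehyde (4-formyl analogue of 15) | O=C1C=C2C(C=O)=CO[C@@H](OC(=O)C=C(C)C)[C@@H]2[C@@]1(O)COC(=O)CC(C)C
F8 | step 14 | C7,C11 diol | O[C@H]1C=C2C(CO)=CO[C@@H](OC(=O)C=C(C)C)[C@@H]2[C@@]1(O)COC(=O)CC(C)C
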